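**Strategy.** The route rests on disconnecting the ring-fusion bond C5–C10 of ring A. Its key step turns an open C20 chain into the bromocyclohexane: hydrogen-atom transfer to the C10=C20 methylene creates the angular methyl and a tertiary C10 radical, which closes 6-exo onto C5 of a vinyl sulfone and so sets C10 and C5 in one operation. It exploits the congested C4(gem-dimethyl)–C5–C10(methyl) array of ring A. The precursor draws C13 from (R)-linalool, C8/C9 from a Sharpless epoxide opened by an alkenyl Grignard reagent, and C3–Br from a β-lactone opened by bromide. The sulfone afterwards closes ring B (C6–C7) onto a C7–C8 epoxide and is removed.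

Key step: step 14

Remark: atoms are labelled by labdane numbering (C3 carries Br, C8 and C13 carry OH, C20 is the methyl on C10) also in open-chain intermediates, and (R)-linalool of high enantiomeric purity is taken as a commercial starting material.

**Step 1**
Reactants: 1 2,3-dibromoprop-1-ene; 2 (1,3-dioxolan-2-ylmethyl)magnesium bromide
Product: 3 2-(3-bromobut-3-en-1-yl)-1,3-dioxolane
Conditions: CuI (5 mol%), THF, 0 °C → rt
Reagents that add atoms: none
Why: Copper-catalysed allylic substitution of the allylic C–Br bond by the Grignard reagent (SN2 and SN2′ converge on the same product) should leave the vinylic bromide untouched and joins C1 to C2.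

**Step 2**
Reactants: 4 (R)-linalool
Product: 5 (3R)-3,7-dimethyl-3-(triethylsilyloxy)octa-1,6-diene
Conditions: TESOTf, 2,6-lutidine, CH2Cl2, −78 → 0 °C
Reagents that add atoms: triethylsilyl trifluoromethanesulfonate CC[Si](CC)(CC)OS(=O)(=O)C(F)(F)F
Why: Silyl triflate silylation of the tertiary alcohol masks the C13 hydroxyl, which would otherwise open the later C8–C9 epoxide intramolecularly; C13 (R) is untouched.

**Step 3**
Reactants: 5 (3R)-3,7-dimethyl-3-(triethylsilyloxy)octa-1,6-diene
Product: 6 (2E,6R)-2,6-dimethyl-6-(triethylsilyloxy)octa-2,7-dien-1-ol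
Conditions: SeO2 (cat.), t-BuOOH, salicylic acid (cat.), CH2Cl2, rt
Reagents that add atoms: tert-butyl hydroperoxide CC(C)(C)OO
Why: SeO2 allylic oxidation (ene reaction then [2,3]-sigmatropic shift) should hydroxylate only the (E)-methyl (C7) of the trisubstituted alkene and leave the vinyl group alone.

**Step 4**
Reactants: 6 (2E,6R)-2,6-dimethyl-6-(triethylsilyloxy)octa-2,7-dien-1-ol
Product: 7 [(2S,3S)-2-methyl-3-[(3R)-3-methyl-3-(triethylsilyloxy)pent-4-en-1-yl]oxiran-2-yl]methanol
Conditions: Ti(OiPr)4 (cat.), L-(+)-diethyl tartrate, t-BuOOH, 4 Å MS, CH2Cl2, −20 °C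
Reagents that add atoms: tert-butyl hydroperoxide CC(C)(C)OO
Why: Sharpless asymmetric epoxidation of the primary (E)-allylic alcohol with L-(+)-tartrate should give the (2S,3S)-epoxy alcohol by reagent control, setting C8 and C9 of the epoxide, while the silylated tertiary allylic site cannot bind titanium.

**Step 5**
Reactants: 3 2-(3-bromobut-3-en-1-yl)-1,3-dioxolane; 7 [(2S,3S)-2-methyl-3-[(3R)-3-methyl-3-(triethylsilyloxy)pent-4-en-1-yl]oxiran-2-yl]methanol
Product: 9 (2R,3S,6R)-3-[4-(1,3-dioxolan-2-yl)but-1-en-2-yl]-2,6-dimethyl-6-(triethylsilyloxy)oct-7-ene-1,2-diol, via alkenylmagnesium bromide 8 (not isolated)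
Conditions: 3, Mg, THF; then 7 (pre-treated with MeMgBr, 1 equiv), CuI (10 mol%), THF, −30 → 0 °C; aq. NH4Cl
Reagents that add atoms: none
Why: Copper-catalysed SN2 opening of the 2-methyl-2,3-epoxy alcohol by the alkenyl Grignard reagent should occur at the less substituted C9 with inversion, which fixes C9 (S) and leaves the tertiary carbinol C8 as set in step 4.

**Step 6**
Reactants: 9 (2R,3S,6R)-3-[4-(1,3-dioxolan-2-yl)but-1-en-2-yl]-2,6-dimethyl-6-(triethylsilyloxy)oct-7-ene-1,2-diol
Product: 10 7,8-cyclic carbonate of diol 9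
Conditions: CDI, DMAP (cat.), toluene, 60 °C
Reagents that add atoms: 1,1'-carbonyldiimidazole O=C(n1ccnc1)n1ccnc1
Why: Carbonylation of the 1,2-diol to the five-membered cyclic carbonate protects the C7 and C8 hydroxyls through the acidic and Lewis acidic steps that follow; no stereocentre is touched.

**Step 7**
Reactants: 10 7,8-cyclic carbonate of diol 9
Product: 11 (5S,8R)-8-hydroxy-8-methyl-4-methylidene-5-[(4R)-4-methyl-2-oxo-1,3-dioxolan-4-yl]dec-9-enal
Conditions: PPTS, acetone/H2O, 55 °C
Reagents that add atoms: water O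
Why: Mild acid-catalysed acetal hydrolysis should free the C3 aldehyde and cleave the silyl ether in the same operation, while the cyclic carbonate is stable to acid.

**Step 8**
Reactants: 11 (5S,8R)-8-hydroxy-8-methyl-4-methylidene-5-[(4R)-4-methyl-2-oxo-1,3-dioxolan-4-yl]dec-9-enal; 12 1-methoxy-2-methyl-1-(trimethylsilyloxy)prop-1-ene
Product: 13 methyl (3S,7S,10R)-3,10-dihydroxy-2,2,10-trimethyl-6-methylidene-7-[(4R)-4-methyl-2-oxo-1,3-dioxolan-4-yl]dodec-11-enoate
Conditions: N-Ts-D-valine, BH3·THF, CH2Cl2, 0 °C → rt; then 11, 12, −78 °C; pH 7 buffer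
Reagents that add atoms: none
Why: Mukaiyama aldol addition promoted by the chiral oxazaborolidinone from N-tosyl-D-valine and borane should add the ketene acetal to one face of the aldehyde under reagent control, building C4 with its two methyls and setting C3 as the (S)-carbinol.

**Step 9**
Reactants: 13 methyl (3S,7S,10R)-3,10-dihydroxy-2,2,10-trimethyl-6-methylidene-7-[(4R)-4-methyl-2-oxo-1,3-dioxolan-4-yl]dodec-11-enoate
Product: 14 (3S,7S,10R)-7-[(2R)-1,2-dihydroxypropan-2-yl]-3,10-dihydroxy-2,2,10-trimethyl-6-methylidenedodec-11-enoic acid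
Conditions: LiOH, THF/MeOH/H2O, 40 °C; then 1 M HCl to pH 3
Reagents that add atoms: lithium hydroxide [Li+].[OH-]
Why: Saponification should cleave the methyl ester and the cyclic carbonate together, giving the β-hydroxy acid needed for lactonisation and returning the C7/C8 diol.

**Step 10**
Reactants: 14 (3S,7S,10R)-7-[(2R)-1,2-dihydroxypropan-2-yl]-3,10-dihydroxy-2,2,10-trimethyl-6-methylidenedodec-11-enoic acid
Product: 15 (2R,3S,6R)-3-{4-[(2S)-3,3-dimethyl-4-oxooxetan-2-yl]but-1-en-2-yl}-2,6-dihydroxy-2,6-dimethyloct-7-en-1-yl 4-methylbenzenesulfonate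
Conditions: TsCl (3 equiv), pyridine, 0–4 °C
Reagents that add atoms: 4-methylbenzenesulfonyl chloride Cc1ccc(cc1)S(Cl)(=O)=O
Why: Carboxyl activation by the sulfonyl chloride should let the C3 hydroxyl close the β-lactone with retention at C3, while the primary C7 hydroxyl is tosylated in the same flask and the two tertiary hydroxyls stay free.

**Step 11**
Reactants: 15 β-lactone tosylate (name as in step 10)
Product: 16 (3R,7S,10R)-3-bromo-10-hydroxy-7-[(2R)-2-hydroxy-1-(tosyloxy)propan-2-yl]-2,2,10-trimethyl-6-methylidenedodec-11-enoic acid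
Conditions: MgBr2·OEt2, Et2O, 0 °C → rt; 1 M HCl work-up
Reagents that add atoms: magnesium bromide [Mg+2].[Br-].[Br-]
Why: SN2 alkyl–oxygen cleavage of the strained β-lactone by bromide at C3 should proceed with inversion to the (3R)-bromide, because ring strain and the tied-back α-substituents make this neopentyl-type centre accessible.

**Step 12**
Reactants: 16 (3R,7S,10R)-3-bromo acid (name as in step 11)
Product: 18 (3R,7S,10R)-3-bromo-10-hydroxy-7-[(2R)-2-hydroxy-1-(tosyloxy)propan-2-yl]-2,2,10-trimethyl-6-methylidenedodec-11-enal, via acyl imidazolide 17 (not isolated)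
Conditions: CDI, CH2Cl2, rt; then DIBAL-H, −78 °C; Rochelle salt
Reagents that add atoms: none
Why: Acyl imidazolide formation followed by low-temperature hydride reduction should stop at the C5 aldehyde, which has no α-hydrogen and so cannot lose HBr; immediate activation keeps the β-bromo carboxylate from fragmenting.

**Step 13**
Reactants: 18 (3R,7S,10R)-3-bromo aldehyde (name as in step 12); 19 diethyl [(phenylsulfonyl)methyl]phosphonate
Product: 21 (3R,8R,9S,13R,5E)-3-bromo-7,8-epoxy-6-(phenylsulfonyl)-5,10:6,7-disecolabda-5,10(20),14-trien-13-ol, via vinyl sulfone tosylate 20 (not isolated)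
Conditions: 19, NaH (3.5 equiv), THF, 0 °C → rt
Reagents that add atoms: none
Why: Horner–Wadsworth–Emmons olefination with the sulfonyl-stabilised phosphonate should give the (E)-vinyl sulfone (C5=C6), and the excess base closes the β-hydroxy tosylate to the C7–C8 epoxide by Williamson displacement with retention at C8.

**Step 14**
Reactants: 21 (3R,8R,9S,13R,5E)-3-bromo-7,8-epoxy-6-(phenylsulfonyl)-5,10:6,7-disecolabda-5,10(20),14-trien-13-ol
Product: 22 (3R,5S,8R,9S,10S,13R)-3-bromo-7,8-epoxy-6-(phenylsulfonyl)-6,7-secolabd-14-en-13-ol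
Conditions: Fe(acac)3, PhSiH3, EtOH/ethylene glycol, 60 °C
Reagents that add atoms: none
Why: An iron hydride formed from Fe(acac)3 and PhSiH3 transfers a hydrogen atom to C20 of the 1,1-disubstituted alkene, the only alkene that gives a tertiary radical, and the nucleophilic C10 radical adds to C5, the β-carbon of the vinyl sulfone, after which the α-sulfonyl radical is reduced and protonated. The closest known reaction type is the hydrogen-atom-transfer-initiated reductive coupling of unactivated alkenes with vinyl sulfones and related acceptors (a Giese-type conjugate addition), which is known to forge quaternary centres beside fully substituted carbons. Ring A is closed in the 6-exo-trig mode through a chair transition state with the sulfonylvinyl group equatorial at C5. At C10 the small C20 methyl should take the axial site syn to the axial C4 methyl because the branched C9 substituent cannot, which gives the trans relationship of C5–H and the C10 methyl. The face of the C10 radical is selected by the C9 stereocentre: C9–H sits in the congested sector next to C5/C6 and the bulky epoxide carbon C8 lies anti to the forming C5–C10 bond, and in this chair the C3 bromine is equatorial. The step needs chemoselective hydrogen-atom transfer and fast closure; the 1,1-disubstituted alkene is more reactive than the monosubstituted C14=C15 alkene, and the polarity-matched acceptor should outrun both addition to the distal vinyl group and simple reduction.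

**Step 15**
Reactants: 22 (3R,5S,8R,9S,10S,13R)-3-bromo-7,8-epoxy-6-(phenylsulfonyl)-6,7-secolabd-14-en-13-ol
Product: 23 (3R,5S,8S,9S,10S,13R)-3-bromo-6-(phenylsulfonyl)labd-14-ene-8,13-diol (C6 epimers)
Conditions: LDA (3 equiv), THF, −78 °C → rt; aq. NH4Cl
Reagents that add atoms: none
Why: Intramolecular alkylation of the α-sulfonyl carbanion by the epoxide at the primary C7 (6-endo-tet, the quaternary C8 being inaccessible) should close ring B and release the C8 alkoxide with the configuration fixed in step 4; the new C6 centre is removed in the next step.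

**Step 16**
Reactants: 23 (3R,5S,8S,9S,10S,13R)-3-bromo-6-(phenylsulfonyl)labd-14-ene-8,13-diol
Product: 24 (3R,5S,8S,9S,10R,13R)-3-bromolabd-14-ene-8,13-diol
Conditions: Mg, MeOH, 50 °C
Reagents that add atoms: none
Why: Reductive desulfonylation by single-electron transfer from magnesium should cleave the C6–S bond and leave C6 as CH2, the hindered equatorial secondary bromide and the isolated vinyl group being reduced more slowly.

**Compound list**

1 | 2,3-dibromoprop-1-ene | C=C(Br)CBr | starting material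
2 | (1,3-dioxolan-2-ylmethyl)magnesium bromide | Br[Mg]CC1OCCO1 | starting material
3 | 2-(3-bromobut-3-en-1-yl)-1,3-dioxolane | C=C(Br)CCC1OCCO1 | intermediate
4 | (R)-linalool, (3R)-3,7-dimethylocta-1,6-dien-3-ol | C=C[C@](C)(O)CCC=C(C)C | starting material
5 | (3R)-3,7-dimethyl-3-(triethylsilyloxy)octa-1,6-diene | C=C[C@](C)(O[Si](CC)(CC)CC)CCC=C(C)C | intermediate
6 | (2E,6R)-2,6-dimethyl-6-(triethylsilyloxy)octa-2,7-dien-1-ol | C=C[C@](C)(O[Si](CC)(CC)CC)CC/C=C(\C)CO | intermediate
7 | [(2S,3S)-2-methyl-3-[(3R)-3-methyl-3-(triethylsilyloxy)pent-4-en-1-yl]oxiran-2-yl]methanol | C=C[C@](C)(O[Si](CC)(CC)CC)CC[C@@H]1O[C@@]1(C)CO | intermediate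
8 | [4-(1,3-dioxolan-2-yl)but-1-en-2-yl]magnesium bromide | C=C([Mg]Br)CCC1OCCO1 | intermediate
9 | (2R,3S,6R)-3-[4-(1,3-dioxolan-2-yl)but-1-en-2-yl]-2,6-dimethyl-6-(triethylsilyloxy)oct-7-ene-1,2-diol | C=C[C@](C)(O[Si](CC)(CC)CC)CC[C@H]([C@@](C)(O)CO)C(=C)CCC1OCCO1 | intermediate
10 | (4R)-4-[(4S,7R)-1-(1,3-dioxolan-2-yl)-7-methyl-3-methylidene-7-(triethylsilyloxy)non-8-en-4-yl]-4-methyl-1,3-dioxolan-2-one (7,8-cyclic carbonate of 9) | C=C[C@](C)(O[Si](CC)(CC)CC)CC[C@H]([C@]1(C)COC(=O)O1)C(=C)CCC1OCCO1 | intermediate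
11 | (5S,8R)-8-hydroxy-8-methyl-4-methylidene-5-[(4R)-4-methyl-2-oxo-1,3-dioxolan-4-yl]dec-9-enal | C=C[C@](C)(O)CC[C@H]([C@]1(C)COC(=O)O1)C(=C)CCC=O | intermediate
12 | 1-methoxy-2-methyl-1-(trimethylsilyloxy)prop-1-ene | COC(O[Si](C)(C)C)=C(C)C | starting material
13 | methyl (3S,7S,10R)-3,10-dihydroxy-2,2,10-trimethyl-6-methylidene-7-[(4R)-4-methyl-2-oxo-1,3-dioxolan-4-yl]dodec-11-enoate | C=C[C@](C)(O)CC[C@H]([C@]1(C)COC(=O)O1)C(=C)CC[C@H](O)C(C)(C)C(=O)OC | intermediate
14 | (3S,7S,10R)-7-[(2R)-1,2-dihydroxypropan-2-yl]-3,10-dihydroxy-2,2,10-trimethyl-6-methylidenedodec-11-enoic acid | C=C[C@](C)(O)CC[C@H]([C@@](C)(O)CO)C(=C)CC[C@H](O)C(C)(C)C(=O)O | intermediate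
15 | (2R,3S,6R)-3-{4-[(2S)-3,3-dimethyl-4-oxooxetan-2-yl]but-1-en-2-yl}-2,6-dihydroxy-2,6-dimethyloct-7-en-1-yl 4-methylbenzenesulfonate | C=C[C@](C)(O)CC[C@H]([C@@](C)(O)COS(=O)(=O)c1ccc(C)cc1)C(=C)CC[C@@H]1OC(=O)C1(C)C | intermediate
16 | (3R,7S,10R)-3-bromo-10-hydroxy-7-[(2R)-2-hydroxy-1-(tosyloxy)propan-2-yl]-2,2,10-trimethyl-6-methylidenedodec-11-enoic acid | C=C[C@](C)(O)CC[C@H]([C@@](C)(O)COS(=O)(=O)c1ccc(C)cc1)C(=C)CC[C@@H](Br)C(C)(C)C(=O)O | intermediate
17 | N-acylimidazole (imidazolide) of acid 16 | C=C[C@](C)(O)CC[C@H]([C@@](C)(O)COS(=O)(=O)c1ccc(C)cc1)C(=C)CC[C@@H](Br)C(C)(C)C(=O)n1ccnc1 | intermediate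
18 | (3R,7S,10R)-3-bromo-10-hydroxy-7-[(2R)-2-hydroxy-1-(tosyloxy)propan-2-yl]-2,2,10-trimethyl-6-methylidenedodec-11-enal | C=C[C@](C)(O)CC[C@H]([C@@](C)(O)COS(=O)(=O)c1ccc(C)cc1)C(=C)CC[C@@H](Br)C(C)(C)C=O | intermediate
19 | diethyl [(phenylsulfonyl)methyl]phosphonate | CCOP(=O)(CS(=O)(=O)c1ccccc1)OCC | starting material
20 | (3R,8R,9S,13R,5E)-3-bromo-6-(phenylsulfonyl)-7-(tosyloxy)-5,10:6,7-disecolabda-5,10(20),14-triene-8,13-diol | C=C[C@](C)(O)CC[C@H]([C@@](C)(O)COS(=O)(=O)c1ccc(C)cc1)C(=C)CC[C@@H](Br)C(C)(C)/C=C/S(=O)(=O)c1ccccc1 | intermediate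
21 | (3R,8R,9S,13R,5E)-3-bromo-7,8-epoxy-6-(phenylsulfonyl)-5,10:6,7-disecolabda-5,10(20),14-trien-13-ol | C=C[C@](C)(O)CC[C@H]([C@]1(C)CO1)C(=C)CC[C@@H](Br)C(C)(C)/C=C/S(=O)(=O)c1ccccc1 | intermediate
22 | (3R,5S,8R,9S,10S,13R)-3-bromo-7,8-epoxy-6-(phenylsulfonyl)-6,7-secolabd-14-en-13-ol | C=C[C@](C)(O)CC[C@H]([C@]1(C)CO1)[C@]2(C)CC[C@@H](Br)C(C)(C)[C@H]2CS(=O)(=O)c1ccccc1 | intermediate
23 | (3R,5S,8S,9S,10S,13R)-3-bromo-6-(phenylsulfonyl)labd-14-ene-8,13-diol (C6 epimers) | C=C[C@](C)(O)CC[C@H]1[C@]2(C)CC[C@@H](Br)C(C)(C)[C@H]2C(S(=O)(=O)c3ccccc3)C[C@]1(C)O | intermediate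
24 | (3R,5S,8S,9S,10R,13R)-3-bromolabd-14-ene-8,13-diol | C=C[C@](C)(O)CC[C@H]1[C@]2(C)CC[C@@H](Br)C(C)(C)[C@H]2CC[C@]1(C)O | target

**Totals.** Total step count: 16. Longest linear sequence: 15 steps (steps 2–16 from (R)-linalool; step 1 is a one-step side branch).

**Steps most likely to fail**

**Step 14 (key step).** The hydrogen-atom transfer may not discriminate well enough between the 1,1-disubstituted alkene and the C14=C15 vinyl group, and the tertiary radical may be reduced before it closes. The fallback generates the same C10 radical regiospecifically from an epoxide with Cp2TiCl.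
- It sets out from aldehyde 18. Olefination with 19 under LiCl/DBU in MeCN keeps the tosylate and gives the vinyl sulfone tosylate 20 as an isolated compound.
- mCPBA should epoxidise only the electron-rich 1,1-disubstituted alkene, giving the C10–C20 epoxide F1.
- Cp2TiCl (from Cp2TiCl2 and Zn) opens it homolytically to the β-titanoxy tertiary C10 radical, which closes 6-exo onto the vinyl sulfone to give the C20 primary alcohol F2.
- Dess–Martin oxidation gives the C20 aldehyde F3, condensation with TsNHNH2 the tosylhydrazone F4, and reduction with catecholborane/NaOAc the C20 methyl compound F5.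
- Treatment of F5 with LDA closes the C7–C8 epoxide and then ring B, so the route is rejoined at 23.

**Step 16.** Electron transfer to the secondary C3–Br bond may compete with cleavage of the C6–S bond, so that bromine is lost during desulfonylation. The fallback replaces the sulfone by an ester that is removed by oxidative decarboxylation.
- It sets out from aldehyde 18. Horner–Wadsworth–Emmons reaction with trimethyl phosphonoacetate/NaH gives the (E)-enoate epoxide F6.
- The Fe(acac)3/PhSiH3 closure of step 14 gives the ring A ester F7.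
- LDA closes ring B by ester enolate opening of the epoxide at C7 to the hydroxy ester F8.
- LiOH gives the acid F9.
- Photoredox hydrodecarboxylation (9-mesityl-10-methylacridinium tetrafluoroborate, PhSSPh, 2,6-lutidine, trifluoroethanol, blue light) replaces CO2H by H and returns to the route at the target 24.

**Step 8.** The free tertiary hydroxyl and the carbonate may bind the boron promoter and erode the enantioface selection of the aldol addition. The fallback sets C3 by reagent-controlled ketone reduction instead.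
- It sets out from aldehyde 11. A Reformatsky reaction with methyl 2-bromo-2-methylpropanoate and Zn gives the C3-epimeric β-hydroxy esters F10.
- Dess–Martin oxidation gives the β-keto ester F11.
- Reduction with (−)-B-chlorodiisopinocampheylborane, which differentiates the tert-alkyl side from the CH2 side of the ketone, should give the (3S)-alcohol and returns to the route at 13.

Further compounds
F1 | step 14 | C10–C20 epoxide of vinyl sulfone tosylate 20 (epimers at C10) | C=C[C@](C)(O)CC[C@H]([C@@](C)(O)COS(=O)(=O)c1ccc(C)cc1)C1(CO1)CC[C@@H](Br)C(C)(C)/C=C/S(=O)(=O)c1ccccc1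
F2 | step 14 | 3-bromo-6-(phenylsulfonyl)-7-(tosyloxy)-6,7-secolabd-14-ene-8,13,20-triol with the ring A configuration of 22 | C=C[C@](C)(O)CC[C@H]([C@@](C)(O)COS(=O)(=O)c1ccc(C)cc1)[C@]2(CO)CC[C@@H](Br)C(C)(C)[C@H]2CS(=O)(=O)c1ccccc1
F3 | step 14 | C20 aldehyde from F2 | C=C[C@](C)(O)CC[C@H]([C@@](C)(O)COS(=O)(=O)c1ccc(C)cc1)[C@]2(C=O)CC[C@@H](Br)C(C)(C)[C@H]2CS(=O)(=O)c1ccccc1
F4 | step 14 | C20 tosylhydrazone of F3 | C=C[C@](C)(O)CC[C@H]([C@@](C)(O)COS(=O)(=O)c1ccc(C)cc1)[C@]2(C=NNS(=O)(=O)c3ccc(C)cc3)CC[C@@H](Br)C(C)(C)[C@H]2CS(=O)(=O)c1ccccc1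
F5 | step 14 | 3-bromo-6-(phenylsulfonyl)-7-(tosyloxy)-6,7-secolabd-14-ene-8,13-diol with the ring A configuration of 22 | C=C[C@](C)(O)CC[C@H]([C@@](C)(O)COS(=O)(=O)c1ccc(C)cc1)[C@]2(C)CC[C@@H](Br)C(C)(C)[C@H]2CS(=O)(=O)c1ccccc1
F6 | step 16 | methyl (E)-enoate analogue of 21 (CO2CH3 on C6 in place of the sulfonyl group) | C=C[C@](C)(O)CC[C@H]([C@]1(C)CO1)C(=C)CC[C@@H](Br)C(C)(C)/C=C/C(=O)OC
F7 | step 16 | methyl ester analogue of 22 (ring A closed, CH2CO2CH3 on C5) | C=C[C@](C)(O)CC[C@H]([C@]1(C)CO1)[C@]2(C)CC[C@@H](Br)C(C)(C)[C@H]2CC(=O)OC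
F8 | step 16 | 6-(methoxycarbonyl) derivative of 24 (C6 epimers) | C=C[C@](C)(O)CC[C@H]1[C@]2(C)CC[C@@H](Br)C(C)(C)[C@H]2C(C(=O)OC)C[C@]1(C)O
F9 | step 16 | 6-carboxylic acid derivative of 24 (C6 epimers) | C=C[C@](C)(O)CC[C@H]1[C@]2(C)CC[C@@H](Br)C(C)(C)[C@H]2C(C(=O)O)C[C@]1(C)O
F10 | step 8 | C3-epimeric mixture of β-hydroxy ester 13 | C=C[C@](C)(O)CC[C@H]([C@]1(C)COC(=O)O1)C(=C)CCC(O)C(C)(C)C(=O)OC
F11 | step 8 | 3-oxo analogue of 13 (β-keto ester) | C=C[C@](C)(O)CC[C@H]([C@]1(C)COC(=O)O1)C(=C)CCC(=O)C(C)(C)C(=O)OC
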